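**Retrosynthetic overview**
1. Target 18 ← bis-TBS ether 17 by buffered fluoride desilylation. Acid is avoided at the end because a 2'-hydroxyisoflav-3-ene with this electron-rich A ring would risk cyclising to a pterocarpan.
2. Pyran ring of 17 (C4–C3 and O1–C2 bonds) ← salicylaldehyde 8 + α-arylvinylboronic acid 14, by a new amine-catalysed borono-Mannich / o-quinone methide / oxa-6π annulation. This is the only ring formed; rings A and B are bought.
3. 8 ← C2-symmetric phenol 6 by ortho-formylation (both ortho sites equivalent) ← 3,5-dimethoxyphenol 1 via TIPS ether 2, lithiation between the two OMe groups and prenylation with 3.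
4. 14 ← vinyl boronate 13 ← enol triflate 12 ← bis-TBS ketone 10 ← 2',4'-dihydroxyacetophenone 9.

Assumption: the target SMILES has no stereocentre and no stereogenic double bond, so the compound is achiral and "single enantiomer" needs no stereocontrol.
Convention: numbered compounds are the substrates and building blocks; auxiliary reagents that leave atoms in a product appear only on the "Reagents that add atoms" line.

**Step 1**
Reactants: 1 3,5-dimethoxyphenol
Product: 2 (3,5-dimethoxyphenoxy)tri(propan-2-yl)silane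
Conditions: TIPSCl (1.2 equiv), imidazole (2.5 equiv), DMF, rt, 12 h
Reagents that add atoms: triisopropylsilyl chloride, CC(C)[Si](Cl)(C(C)C)C(C)C
Why: Standard phenol O-silylation; TIPS is chosen because it is not a directing group, shields both of its ortho positions and survives n-BuLi.

**Step 2**
Reactants: 2 (3,5-dimethoxyphenoxy)tri(propan-2-yl)silane; 3 1-bromo-3-methylbut-2-ene (prenyl bromide)
Product: 5 [3,5-dimethoxy-4-(3-methylbut-2-en-1-yl)phenoxy]tri(propan-2-yl)silane, via aryllithium 4 (not isolated)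
Conditions: n-BuLi (1.2 equiv), THF, 0 °C → rt, 2 h; then CuI (10 mol %), 3 (1.5 equiv), −78 °C → rt
Reagents that add atoms: none
Why: Directed ortho-metalation at the C–H flanked by two OMe groups (the bulky OTIPS group does not direct), followed by copper-catalysed SN2 allylation of the aryllithium with prenyl bromide.

**Step 3**
Reactants: 5 [3,5-dimethoxy-4-(3-methylbut-2-en-1-yl)phenoxy]tri(propan-2-yl)silane
Product: 6 3,5-dimethoxy-4-(3-methylbut-2-en-1-yl)phenol
Conditions: TBAF (1.2 equiv), AcOH (1.2 equiv), THF, 0 °C → rt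
Reagents that add atoms: none
Why: Fluoride-induced cleavage of the aryl silyl ether (Si–F bond formation), buffered with AcOH so the electron-rich phenol is not left as a phenoxide.

**Step 4**
Reactants: 6 3,5-dimethoxy-4-(3-methylbut-2-en-1-yl)phenol
Product: 8 2-hydroxy-4,6-dimethoxy-5-(3-methylbut-2-en-1-yl)benzaldehyde, via salicyl alcohol 7 (not isolated)
Conditions: MgCl2 (1.5 equiv), Et3N (3.8 equiv), (CH2O)n (7 equiv), MeCN, reflux, 4 h; then 1 M HCl, 0 °C
Reagents that add atoms: paraformaldehyde (reacts as formaldehyde), C=O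
Why: Casnati–Skattebøl magnesium-mediated ortho-formylation: the magnesium phenoxide delivers formaldehyde only ortho to OH (both sites are equivalent by symmetry), and hydroxymethyl intermediate 7 is oxidised by a second formaldehyde through Oppenauer-type hydride transfer, under conditions that leave the prenyl group alone.

**Step 5**
Reactants: 9 1-(2,4-dihydroxyphenyl)ethan-1-one
Product: 10 1-{2,4-bis[(tert-butyldimethylsilyl)oxy]phenyl}ethan-1-one
Conditions: TBSCl (2.5 equiv), imidazole (5 equiv), DMF, rt, 16 h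
Reagents that add atoms: tert-butyldimethylsilyl chloride, CC(C)(C)[Si](C)(C)Cl
Why: Standard double phenol O-silylation (imidazole/DMF); silyl ethers are chosen because they can be removed at the end without acid.

**Step 6**
Reactants: 10 1-{2,4-bis[(tert-butyldimethylsilyl)oxy]phenyl}ethan-1-one
Product: 12 1-{2,4-bis[(tert-butyldimethylsilyl)oxy]phenyl}ethenyl trifluoromethanesulfonate, via potassium enolate 11 (not isolated)
Conditions: KHMDS (1.1 equiv), THF, −78 °C, 30 min; PhNTf2 (1.15 equiv), −78 °C, 1 h; Et3N-deactivated silica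
Reagents that add atoms: N-phenylbis(trifluoromethanesulfonimide), O=S(=O)(N(c1ccccc1)S(=O)(=O)C(F)(F)F)C(F)(F)F
Why: Enolate O-triflation of a methyl ketone with a single enolisable site; the low temperature and fast trapping of the potassium enolate suppress silyl migration from the ortho oxygen.

**Step 7**
Reactants: 12 1-{2,4-bis[(tert-butyldimethylsilyl)oxy]phenyl}ethenyl trifluoromethanesulfonate
Product: 13 2-(1-{2,4-bis[(tert-butyldimethylsilyl)oxy]phenyl}ethenyl)-4,4,5,5-tetramethyl-1,3,2-dioxaborolane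
Conditions: B2pin2 (1.1 equiv), PdCl2(PPh3)2 (3 mol %), PPh3 (6 mol %), KOPh (1.5 equiv), toluene, 50 °C
Reagents that add atoms: bis(pinacolato)diboron, CC1(C)OB(OC1(C)C)B1OC(C)(C)C(C)(C)O1
Why: Miyaura borylation of an alkenyl triflate (oxidative addition, phenoxide-assisted transmetalation with the diboron, reductive elimination) at a temperature the silyl ethers tolerate.

**Step 8**
Reactants: 13 2-(1-{2,4-bis[(tert-butyldimethylsilyl)oxy]phenyl}ethenyl)-4,4,5,5-tetramethyl-1,3,2-dioxaborolane
Product: 14 (1-{2,4-bis[(tert-butyldimethylsilyl)oxy]phenyl}ethenyl)boronic acid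
Conditions: NaIO4 (3 equiv), NH4OAc (3 equiv), acetone/H2O 1:1, rt, 16 h; used crude
Reagents that add atoms: water, O
Why: Oxidative pinacol-ester deprotection: periodate glycol cleavage removes the pinacol released by hydrolysis and so drives the equilibrium to the free boronic acid under near-neutral conditions.

**Step 9**
Reactants: 8 2-hydroxy-4,6-dimethoxy-5-(3-methylbut-2-en-1-yl)benzaldehyde; 14 (1-{2,4-bis[(tert-butyldimethylsilyl)oxy]phenyl}ethenyl)boronic acid
Product: 17 3-{2,4-bis[(tert-butyldimethylsilyl)oxy]phenyl}-5,7-dimethoxy-6-(3-methylbut-2-en-1-yl)-2H-chromene, via Mannich base 15 (not isolated), via o-quinone methide 16 (not isolated)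
Conditions: 14 (1.5 equiv), Bn2NH (30 mol %), 1,4-dioxane, 90 °C, 24 h, Ar
Reagents that add atoms: none
Why: Proposed new method: Bn2NH condenses with the aldehyde of 8 to an iminium/aminal, the neighbouring phenoxide binds boronic acid 14 and the resulting ate complex transfers the 1-arylvinyl group (through its boron-bearing carbon) to the iminium carbon to give 15 (C4–C3 bond), the electron-rich ring then expels Bn2NH (catalyst turnover) to give (Z)-o-quinone methide 16, and oxa-6π electrocyclisation closes O1–C2 and leaves the C3=C4 double bond with the aryl group at C3; the closest known reaction type is the amine-catalysed Petasis borono-Mannich condensation of salicylaldehydes with β-substituted (E)-alkenylboronic acids to 2-substituted 2H-chromenes, here extended to an α-arylvinylboronic acid to give a 3-aryl-2H-chromene.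

**Step 10**
Reactants: 17 3-{2,4-bis[(tert-butyldimethylsilyl)oxy]phenyl}-5,7-dimethoxy-6-(3-methylbut-2-en-1-yl)-2H-chromene
Product: 18 4-[5,7-dimethoxy-6-(3-methylbut-2-en-1-yl)-2H-chromen-3-yl]benzene-1,3-diol (dehydroglyasperin D)
Conditions: TBAF (2.5 equiv), AcOH (2.5 equiv), THF, 0 °C, Ar
Reagents that add atoms: none
Why: Fluoride desilylation of both aryl TBS ethers under buffered, non-acidic conditions that leave the chromene double bond, the prenyl group and the methyl ethers untouched.

**Compound list**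
1 | 3,5-dimethoxyphenol | COc1cc(O)cc(OC)c1 | starting material
2 | (3,5-dimethoxyphenoxy)tri(propan-2-yl)silane | COc1cc(OC)cc(O[Si](C(C)C)(C(C)C)C(C)C)c1 | intermediate
3 | 1-bromo-3-methylbut-2-ene (prenyl bromide) | CC(C)=CCBr | starting material
4 | {2,6-dimethoxy-4-[(triisopropylsilyl)oxy]phenyl}lithium | [Li]c1c(OC)cc(O[Si](C(C)C)(C(C)C)C(C)C)cc1OC | intermediate (not isolated)
5 | [3,5-dimethoxy-4-(3-methylbut-2-en-1-yl)phenoxy]tri(propan-2-yl)silane | COc1cc(O[Si](C(C)C)(C(C)C)C(C)C)cc(OC)c1CC=C(C)C | intermediate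
6 | 3,5-dimethoxy-4-(3-methylbut-2-en-1-yl)phenol | COc1cc(O)cc(OC)c1CC=C(C)C | intermediate
7 | 2-(hydroxymethyl)-3,5-dimethoxy-4-(3-methylbut-2-en-1-yl)phenol (present as its magnesium phenoxide, drawn neutral) | COc1cc(O)c(CO)c(OC)c1CC=C(C)C | intermediate (not isolated)
8 | 2-hydroxy-4,6-dimethoxy-5-(3-methylbut-2-en-1-yl)benzaldehyde | COc1cc(O)c(C=O)c(OC)c1CC=C(C)C | intermediate
9 | 1-(2,4-dihydroxyphenyl)ethan-1-one (2',4'-dihydroxyacetophenone) | CC(=O)c1ccc(O)cc1O | starting material
10 | 1-{2,4-bis[(tert-butyldimethylsilyl)oxy]phenyl}ethan-1-one | CC(=O)c1ccc(O[Si](C)(C)C(C)(C)C)cc1O[Si](C)(C)C(C)(C)C | intermediate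
11 | potassium 1-{2,4-bis[(tert-butyldimethylsilyl)oxy]phenyl}ethen-1-olate | [K+].[O-]C(=C)c1ccc(O[Si](C)(C)C(C)(C)C)cc1O[Si](C)(C)C(C)(C)C | intermediate (not isolated)
12 | 1-{2,4-bis[(tert-butyldimethylsilyl)oxy]phenyl}ethenyl trifluoromethanesulfonate | C=C(OS(=O)(=O)C(F)(F)F)c1ccc(O[Si](C)(C)C(C)(C)C)cc1O[Si](C)(C)C(C)(C)C | intermediate
13 | 2-(1-{2,4-bis[(tert-butyldimethylsilyl)oxy]phenyl}ethenyl)-4,4,5,5-tetramethyl-1,3,2-dioxaborolane | C=C(B1OC(C)(C)C(C)(C)O1)c1ccc(O[Si](C)(C)C(C)(C)C)cc1O[Si](C)(C)C(C)(C)C | intermediate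
14 | (1-{2,4-bis[(tert-butyldimethylsilyl)oxy]phenyl}ethenyl)boronic acid | C=C(B(O)O)c1ccc(O[Si](C)(C)C(C)(C)C)cc1O[Si](C)(C)C(C)(C)C | intermediate
15 | rac-2-[2-{2,4-bis[(tert-butyldimethylsilyl)oxy]phenyl}-1-(dibenzylamino)prop-2-en-1-yl]-3,5-dimethoxy-4-(3-methylbut-2-en-1-yl)phenol | COc1cc(O)c(C(N(Cc2ccccc2)Cc2ccccc2)C(=C)c2ccc(O[Si](C)(C)C(C)(C)C)cc2O[Si](C)(C)C(C)(C)C)c(OC)c1CC=C(C)C | intermediate (not isolated)
16 | (6Z)-6-(2-{2,4-bis[(tert-butyldimethylsilyl)oxy]phenyl}prop-2-en-1-ylidene)-3,5-dimethoxy-4-(3-methylbut-2-en-1-yl)cyclohexa-2,4-dien-1-one | O=C1C=C(OC)C(CC=C(C)C)=C(OC)/C1=C/C(=C)c1ccc(O[Si](C)(C)C(C)(C)C)cc1O[Si](C)(C)C(C)(C)C | intermediate (not isolated)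
17 | 3-{2,4-bis[(tert-butyldimethylsilyl)oxy]phenyl}-5,7-dimethoxy-6-(3-methylbut-2-en-1-yl)-2H-chromene | COc1cc2c(c(OC)c1CC=C(C)C)C=C(c1ccc(O[Si](C)(C)C(C)(C)C)cc1O[Si](C)(C)C(C)(C)C)CO2 | intermediate
18 | 4-[5,7-dimethoxy-6-(3-methylbut-2-en-1-yl)-2H-chromen-3-yl]benzene-1,3-diol (dehydroglyasperin D) | COc1cc2c(c(OC)c1CC=C(C)C)C=C(c1ccc(O)cc1O)CO2 | target

**Totals**
Total step count: 10. Longest linear sequence: 6 steps (steps 1, 2, 3, 4, 9, 10; the B-ring branch, steps 5, 6, 7, 8, 9, 10, is equally long).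

**Three steps most likely to fail**

Step 2. The risk is lithiation next to OTIPS instead of between the OMe groups, plus some SN2' allylation. The fallback sets out from prenyl bromide 3 and comes back to the route at phenol 6, bypassing steps 1–3. Commercial 1,3-dimethoxybenzene F1 is lithiated with n-BuLi in THF at 0 °C at its only doubly activated position to give (2,6-dimethoxyphenyl)lithium F2, which is alkylated with 3 to give 1,3-dimethoxy-2-(3-methylbut-2-en-1-yl)benzene F3. Sterically controlled iridium-catalysed C–H borylation ([Ir(OMe)(cod)]2, dtbpy, B2pin2, THF, 80 °C) can then only take place at C5, the one C–H with no ortho substituent, and gives 2-[3,5-dimethoxy-4-(3-methylbut-2-en-1-yl)phenyl]-4,4,5,5-tetramethyl-1,3,2-dioxaborolane F4. Oxidation with H2O2/NaOH in THF/H2O at 0 °C converts F4 into 6.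

Step 6. The risk is silyl migration from the ortho oxygen to the enolate oxygen and the lability of the electron-rich α-arylvinyl triflate. The fallback sets out from ketone 10 and comes back at boronate 13 without any enolate. Hydrazine hydrate and Et3N in EtOH convert 10 into (E)-(1-{2,4-bis[(tert-butyldimethylsilyl)oxy]phenyl}ethylidene)hydrazine F5. Barton iodination (I2, tetramethylguanidine, THF, 0 °C) turns F5 into 2,4-bis[(tert-butyldimethylsilyl)oxy]-1-(1-iodoethenyl)benzene F6. Miyaura borylation of F6 under the step 7 conditions gives 13.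

Step 9 (the proposed new method). The risks are slow iminium formation at the hindered, chelated, electron-rich aldehyde, slow transfer of the α-branched alkenyl group, and protodeboronation of 14. The fallback uses known chemistry, sets out from aldehyde 8 and enol triflate 12, and comes back at 17; steps 7 and 8 are then not needed. Nozaki–Hiyama–Kishi coupling (CrCl2, cat. NiCl2, DMF, rt) converts 12 into {1-[2,4-bis(tert-butyldimethylsilyloxy)phenyl]ethenyl}chromium(III) dichloride F7, which adds to the aldehyde of 8 to give rac-2-(2-{2,4-bis[(tert-butyldimethylsilyl)oxy]phenyl}-1-hydroxyprop-2-en-1-yl)-3,5-dimethoxy-4-(3-methylbut-2-en-1-yl)phenol F8. Heating F8 in toluene at 80–110 °C over 4 Å molecular sieves dehydrates it to the same o-quinone methide 16, which electrocyclises to 17. This is the known thermal cyclodehydration of o-hydroxybenzyl vinyl carbinols to 2H-chromenes.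

**Further compounds**
F1 | step 2 | 1,3-dimethoxybenzene | COc1cccc(OC)c1
F2 | step 2 | (2,6-dimethoxyphenyl)lithium | [Li]c1c(OC)cccc1OC
F3 | step 2 | 1,3-dimethoxy-2-(3-methylbut-2-en-1-yl)benzene | COc1cccc(OC)c1CC=C(C)C
F4 | step 2 | 2-[3,5-dimethoxy-4-(3-methylbut-2-en-1-yl)phenyl]-4,4,5,5-tetramethyl-1,3,2-dioxaborolane | COc1cc(B2OC(C)(C)C(C)(C)O2)cc(OC)c1CC=C(C)C
F5 | step 6 | (E)-(1-{2,4-bis[(tert-butyldimethylsilyl)oxy]phenyl}ethylidene)hydrazine | C/C(=N\N)c1ccc(O[Si](C)(C)C(C)(C)C)cc1O[Si](C)(C)C(C)(C)C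
F6 | step 6 | 2,4-bis[(tert-butyldimethylsilyl)oxy]-1-(1-iodoethenyl)benzene | C=C(I)c1ccc(O[Si](C)(C)C(C)(C)C)cc1O[Si](C)(C)C(C)(C)C
F7 | step 9 | {1-[2,4-bis(tert-butyldimethylsilyloxy)phenyl]ethenyl}chromium(III) dichloride | C=C([Cr](Cl)Cl)c1ccc(O[Si](C)(C)C(C)(C)C)cc1O[Si](C)(C)C(C)(C)C
F8 | step 9 | rac-2-(2-{2,4-bis[(tert-butyldimethylsilyl)oxy]phenyl}-1-hydroxyprop-2-en-1-yl)-3,5-dimethoxy-4-(3-methylbut-2-en-1-yl)phenol | COc1cc(O)c(C(O)C(=C)c2ccc(O[Si](C)(C)C(C)(C)C)cc2O[Si](C)(C)C(C)(C)C)c(OC)c1CC=C(C)C
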